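Assumption: the target SMILES has no stereocentre and no stereogenic double bond, so the compound is achiral and the "single enantiomer" condition needs no stereocontrol.

## Retrosynthetic overview

1. Target 15 ⇐ benzyl ester 14; the acid of the olivetolic half stays masked as its benzyl ester until a final hydrogenolysis.
2. Depside C(=O)–OAr bond: 14 ⇐ cyclic silyl ester 8 + bis-TMS ether 12, by a proposed silyl-transfer-driven acyl transfer (new step).
3. Aryl–C(=O) bond of the chlorinated half: 8 ⇐ aryloxysilanol 7 + CO, by silanol-directed C–H carbonylation at the only free ortho position of phenol 5.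
4. 5 ⇐ 1-bromo-3,5-dimethoxybenzene (Kumada propylation, lithiation/chlorination between the two OMe groups, one O-demethylation); 12 ⇐ olivetol (Stiles carboxylation, benzyl ester, silylation).
5. Rings: both benzene rings are bought; the only ring made is the temporary 1,3,2-dioxasilin-4-one of 8 (step 5), which is opened again in step 9.

## Route

Step 1
Reactants: 1 1-bromo-3,5-dimethoxybenzene
Product: 2 1,3-dimethoxy-5-propylbenzene
Conditions: n-PrMgBr (1.3 equiv), NiCl2(dppp) (2 mol%), THF, 0 °C → reflux, 3 h
Reagents that add atoms: n-propylmagnesium bromide CCC[Mg]Br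
Why: Nickel-catalysed Kumada coupling of an aryl bromide with a primary alkyl Grignard reagent is fast with dppp, which keeps the n-propyl group from isomerising.

Step 2
Reactants: 2 1,3-dimethoxy-5-propylbenzene
Product: 4 2-chloro-1,3-dimethoxy-5-propylbenzene, via aryllithium 3 (not isolated)
Conditions: n-BuLi (1.2 equiv), THF, 0 °C → rt, 2 h; then C2Cl6 (1.3 equiv), −78 °C → rt
Reagents that add atoms: hexachloroethane ClC(Cl)(Cl)C(Cl)(Cl)Cl; n-butyllithium [Li]CCCC (lithium of 3 only)
Why: Directed ortho-metalation takes place only at the carbon between the two methoxy groups, and the electrophilic chlorine of hexachloroethane then places the chlorine there without regiochemical ambiguity.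

Step 3
Reactants: 4 2-chloro-1,3-dimethoxy-5-propylbenzene
Product: 5 2-chloro-3-methoxy-5-propylphenol
Conditions: NaSEt (2.5 equiv), DMF, 110 °C, 3 h; then 1 M HCl
Reagents that add atoms: none
Why: SN2 O-demethylation by thiolate stops after one of the two equivalent methyl ethers, because the aryloxide formed deactivates the ring toward a second cleavage.

Step 4
Reactants: 5 2-chloro-3-methoxy-5-propylphenol
Product: 7 di-tert-butyl(2-chloro-3-methoxy-5-propylphenoxy)silanol, via silyl triflate 6 (not isolated)
Conditions: t-Bu2Si(OTf)2 (1.3 equiv), 2,6-lutidine (3 equiv), CH2Cl2, 0 °C → rt; then sat. aq NaHCO3, THF, rt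
Reagents that add atoms: di-tert-butylsilyl bis(trifluoromethanesulfonate) CC(C)(C)[Si](OS(=O)(=O)C(F)(F)F)(OS(=O)(=O)C(F)(F)F)C(C)(C)C; water O
Why: O-silylation of the phenol by the silyl bis-triflate stops after one displacement for steric reasons, and the remaining Si–OTf bond is hydrolysed to the silanol on bicarbonate work-up.

Step 5
Reactants: 7 di-tert-butyl(2-chloro-3-methoxy-5-propylphenoxy)silanol
Product: 8 2,2-di-tert-butyl-8-chloro-7-methoxy-5-propyl-4H-benzo[d][1,3,2]dioxasilin-4-one
Conditions: Pd(OAc)2 (10 mol%), Boc-Leu-OH (20 mol%), AgOAc (3 equiv), CF3CH2OH (3 equiv), CO (1 atm), DCE, 95 °C, 18 h; filter through Celite and a short silica plug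
Reagents that add atoms: carbon monoxide [C-]#[O+]
Why: Silanol-directed Pd(II) C–H carbonylation, known for simpler aryloxysilanols: the Si–OH group delivers palladium to the only free ortho C–H (the other ortho carbon carries Cl), CO inserts, C–O reductive elimination closes the cyclic silyl ester, and Ag(I) reoxidises Pd(0).

Step 6
Reactants: 9 olivetol (5-pentylbenzene-1,3-diol)
Product: 10 olivetolic acid (2,4-dihydroxy-6-pentylbenzoic acid)
Conditions: methyl magnesium carbonate (2 M in DMF, 3 equiv), 120 °C, 3 h; then cold 2 M HCl
Reagents that add atoms: methyl magnesium carbonate (Stiles reagent) COC(=O)O[Mg]OC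
Why: Stiles carboxylation (a Kolbe–Schmitt-type reaction): magnesium chelation delivers CO2 ortho to one hydroxyl and para to the other, next to the pentyl group, and the stable magnesium salicylate chelate drives the reaction.

Step 7
Reactants: 10 olivetolic acid
Product: 11 benzyl 2,4-dihydroxy-6-pentylbenzoate
Conditions: BnBr (1.05 equiv), KHCO3 (1.1 equiv), DMF, rt, 16 h
Reagents that add atoms: benzyl bromide BrCc1ccccc1
Why: SN2 alkylation of the carboxylate: bicarbonate deprotonates only the carboxylic acid, so both phenols stay free.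

Step 8
Reactants: 11 benzyl 2,4-dihydroxy-6-pentylbenzoate
Product: 12 benzyl 6-pentyl-2,4-bis(trimethylsilyloxy)benzoate
Conditions: HMDS (3 equiv), TMSCl (5 mol%), MeCN, 70 °C, 2 h; evaporate, use crude
Reagents that add atoms: hexamethyldisilazane C[Si](C)(C)N[Si](C)(C)C
Why: O-silylation of both phenols with HMDS is driven by loss of ammonia, and everything else is volatile, so 12 is obtained dry for the next step.

Step 9
Reactants: 8 2,2-di-tert-butyl-8-chloro-7-methoxy-5-propyl-4H-benzo[d][1,3,2]dioxasilin-4-one; 12 benzyl 6-pentyl-2,4-bis(trimethylsilyloxy)benzoate (1.5 equiv)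
Product: 14 benzyl 4-[(3-chloro-2-hydroxy-4-methoxy-6-propylbenzoyl)oxy]-2-hydroxy-6-pentylbenzoate, via silyl-capped depside 13 (not isolated)
Conditions: TBAT (5 mol%), THF, 50 °C, 12 h; then TBAF/AcOH (1:1, 5 equiv), THF, 0 °C → rt
Reagents that add atoms: none
Why: Proposed new method: a silyl-transfer-driven catalytic acyl transfer in which fluoride from TBAT frees a catalytic amount of the unhindered 4-phenoxide of 12, this phenoxide adds to the lactone-like carbonyl of cyclic silyl ester 8 (attack at silicon is blocked by the two tert-butyl groups), and the ring-opened, more basic silanolate, which would otherwise re-close, is capped irreversibly by Me3Si transfer from a further molecule of 12 to give disiloxane 13 while releasing the next phenoxide, so that Si–O–Si formation pulls the unfavourable ring-opening forward, the 2-OTMS group flanked by the benzyl ester does not compete, and buffered fluoride then removes all silicon; the closest known reaction types are the alkoxide opening of 2,2-dimethylbenzodioxinones to salicylate esters and the Lewis-base-catalysed coupling of aryl silyl ethers with acyl fluorides or fluorosulfates.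

Step 10
Reactants: 14 benzyl 4-[(3-chloro-2-hydroxy-4-methoxy-6-propylbenzoyl)oxy]-2-hydroxy-6-pentylbenzoate
Product: 15 4-[(3-chloro-2-hydroxy-4-methoxy-6-propylbenzoyl)oxy]-2-hydroxy-6-pentylbenzoic acid (target)
Conditions: H2 (1 atm), 10% Pd/C, EtOAc, rt, 1–2 h, stopped at full conversion
Reagents that add atoms: none
Why: Hydrogenolysis of the benzyl ester over Pd/C under neutral conditions frees the acid, while the hindered aryl ester and the chloride on the electron-rich ring are left alone in the short reaction time.

## Compound list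

1 | 1-bromo-3,5-dimethoxybenzene | COc1cc(Br)cc(OC)c1 | starting material
2 | 1,3-dimethoxy-5-propylbenzene | CCCc1cc(OC)cc(OC)c1 | intermediate
3 | (2,6-dimethoxy-4-propylphenyl)lithium | CCCc1cc(OC)c([Li])c(OC)c1 | intermediate
4 | 2-chloro-1,3-dimethoxy-5-propylbenzene | CCCc1cc(OC)c(Cl)c(OC)c1 | intermediate
5 | 2-chloro-3-methoxy-5-propylphenol | CCCc1cc(O)c(Cl)c(OC)c1 | intermediate
6 | di-tert-butyl(2-chloro-3-methoxy-5-propylphenoxy)silyl trifluoromethanesulfonate | CCCc1cc(O[Si](OS(=O)(=O)C(F)(F)F)(C(C)(C)C)C(C)(C)C)c(Cl)c(OC)c1 | intermediate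
7 | di-tert-butyl(2-chloro-3-methoxy-5-propylphenoxy)silanol | CCCc1cc(O[Si](O)(C(C)(C)C)C(C)(C)C)c(Cl)c(OC)c1 | intermediate
8 | 2,2-di-tert-butyl-8-chloro-7-methoxy-5-propyl-4H-benzo[d][1,3,2]dioxasilin-4-one | CCCc1cc(OC)c(Cl)c2O[Si](C(C)(C)C)(C(C)(C)C)OC(=O)c12 | intermediate
9 | olivetol (5-pentylbenzene-1,3-diol) | CCCCCc1cc(O)cc(O)c1 | starting material
10 | olivetolic acid (2,4-dihydroxy-6-pentylbenzoic acid) | CCCCCc1cc(O)cc(O)c1C(=O)O | intermediate
11 | benzyl 2,4-dihydroxy-6-pentylbenzoate | CCCCCc1cc(O)cc(O)c1C(=O)OCc1ccccc1 | intermediate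
12 | benzyl 6-pentyl-2,4-bis(trimethylsilyloxy)benzoate | CCCCCc1cc(O[Si](C)(C)C)cc(O[Si](C)(C)C)c1C(=O)OCc1ccccc1 | intermediate
13 | benzyl 4-{[3-chloro-2-({di-tert-butyl[(trimethylsilyl)oxy]silyl}oxy)-4-methoxy-6-propylbenzoyl]oxy}-6-pentyl-2-(trimethylsilyloxy)benzoate | CCCCCc1cc(OC(=O)c2c(CCC)cc(OC)c(Cl)c2O[Si](O[Si](C)(C)C)(C(C)(C)C)C(C)(C)C)cc(O[Si](C)(C)C)c1C(=O)OCc1ccccc1 | intermediate
14 | benzyl 4-[(3-chloro-2-hydroxy-4-methoxy-6-propylbenzoyl)oxy]-2-hydroxy-6-pentylbenzoate | CCCCCc1cc(OC(=O)c2c(CCC)cc(OC)c(Cl)c2O)cc(O)c1C(=O)OCc1ccccc1 | intermediate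
15 | 4-[(3-chloro-2-hydroxy-4-methoxy-6-propylbenzoyl)oxy]-2-hydroxy-6-pentylbenzoic acid | CCCCCc1cc(OC(=O)c2c(CCC)cc(OC)c(Cl)c2O)cc(O)c1C(=O)O | target

## Step count and risks

Total step count: 10. Longest linear sequence: 7 steps (steps 1, 2, 3, 4, 5, 9, 10); the olivetol arm (steps 6, 7, 8) joins at step 9.

The three steps most likely to fail:

**Step 9 (proposed new method).** The ring-opening may be too slow at the hindered carbonyl, or the phenoxide may attack silicon instead. The fallback uses known chemistry; it sets out from 8 (with 11 as partner) and comes back to the route at 14. TBAF in wet THF cleaves the silylene of 8 to the free salicylic acid, 3-chloro-2-hydroxy-4-methoxy-6-propylbenzoic acid F3 (the same acid as F2 below). Trifluoroacetic anhydride in toluene at room temperature turns it into the mixed anhydride, 3-chloro-2-hydroxy-4-methoxy-6-propylbenzoic trifluoroacetic anhydride F4. F4 acylates the free, non-chelated 4-hydroxyl of benzyl ester 11 (the 2-hydroxyl is hydrogen-bonded to the ester) and gives 14 directly. This is the classical depside condensation.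

**Step 5 (C–H carbonylation at a position flanked by the propyl group).** Palladation next to the alkyl chain may be sluggish. The fallback sets out from 5 and comes back to the route at 8, replacing steps 4 and 5. Magnesium-mediated ortho-formylation (MgCl2, Et3N, paraformaldehyde, MeCN, reflux) goes only to the single free ortho position and gives 3-chloro-2-hydroxy-4-methoxy-6-propylbenzaldehyde F1. Pinnick oxidation (NaClO2, NaH2PO4, 2-methyl-2-butene, t-BuOH/water) gives 3-chloro-2-hydroxy-4-methoxy-6-propylbenzoic acid F2. Treatment with t-Bu2Si(OTf)2 and 2,6-lutidine in CH2Cl2 closes the silylene to 8.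

**Step 10 (hydrogenolysis with an aryl chloride present).** Hydrodechlorination could compete. The fallback sets out from 14 and comes back at 15 without hydrogen or palladium: BCl3 with pentamethylbenzene as cation scavenger in CH2Cl2 at −78 °C removes the benzyl group by Lewis-acid ionisation, helped by chelation of boron to the salicylate; the non-chelated methyl ether and the depside ester are left alone at this temperature. No new compound is made (F0).

## Further compounds

F1 | step 5 | 3-chloro-2-hydroxy-4-methoxy-6-propylbenzaldehyde | CCCc1cc(OC)c(Cl)c(O)c1C=O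
F2 | step 5 | 3-chloro-2-hydroxy-4-methoxy-6-propylbenzoic acid | CCCc1cc(OC)c(Cl)c(O)c1C(=O)O
F3 | step 9 | 3-chloro-2-hydroxy-4-methoxy-6-propylbenzoic acid (same compound as F2, here made from 8) | CCCc1cc(OC)c(Cl)c(O)c1C(=O)O
F4 | step 9 | 3-chloro-2-hydroxy-4-methoxy-6-propylbenzoic trifluoroacetic anhydride | CCCc1cc(OC)c(Cl)c(O)c1C(=O)OC(=O)C(F)(F)F
F0 | step 10 | none | none
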